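**Assumption:** the [C@H] centre in the given SMILES is read as (S); heptan-4-one, 1-bromo-8-chlorooctane and (S)-2-methyloxirane are taken as catalogue chemicals.

## Retrosynthetic overview

1. 14 ⇒ 13 + 12: the C6(pyranone)–C11(chain) bond is made by a Pd-catalysed alkyl Negishi coupling. The C6-zincated methoxypyranone is a metalated enol ether, an acyl-anion-type donor at a carbon that is normally electrophilic, and it is joined to a primary alkyl iodide.
2. 12 ⇒ (S)-2-methyloxirane + the Grignard reagent of 1-bromo-8-chlorooctane, acetylated in the same flask, then Cl → I. The stereocentre comes from the epoxide.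
3. 6 ⇒ 5 by O-methylation; 5 ⇒ dianion of 2 + methyl formate (formylation and lactonisation); 2 ⇒ heptan-4-one + dimethyl carbonate.
4. Ring order: the pyranone is the only ring; it is closed in step 2, before the key coupling.

## Route

**Step 1**
Reactants: 1 heptan-4-one
Product: 2 methyl 2-ethyl-3-oxohexanoate
Conditions: NaH (2.2 equiv), (MeO)2CO (3 equiv), THF, reflux; aq. HCl
Reagents that add atoms: dimethyl carbonate, COC(=O)OC
Why: Claisen-type C-acylation (carbomethoxylation) of the sodium enolate of a symmetrical ketone, driven by irreversible deprotonation of the beta-keto ester product; symmetry removes any regiochemical question.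

**Step 2**
Reactants: 2 methyl 2-ethyl-3-oxohexanoate
Product: 5 3,5-diethyl-4-hydroxy-2H-pyran-2-one, via dilithium dienolate 3 (not isolated), via methyl 2-ethyl-4-formyl-3-oxohexanoate 4 (not isolated)
Conditions: LiN(iPr)2 (2.3 equiv), THF, −78 → 0 °C; HCO2Me (3 equiv), −78 °C; aq. HCl; crude 4, DBU, toluene, 60 °C
Reagents that add atoms: methyl formate, COC=O
Why: Huckin–Weiler dianion chemistry: the gamma-carbanion of the beta-keto ester dianion undergoes Claisen formylation, and DBU then triggers enol-lactonisation (formyl enolate oxygen onto the ester, loss of methanol) to the aromatic 4-hydroxy-2-pyranone, which closes the only ring.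

**Step 3**
Reactants: 5 3,5-diethyl-4-hydroxy-2H-pyran-2-one
Product: 6 3,5-diethyl-2-methoxy-4H-pyran-4-one
Conditions: MeOTf (1.2 equiv), CH2Cl2, 0 °C → rt; aq. NaHCO3
Reagents that add atoms: methyl trifluoromethanesulfonate, COS(=O)(=O)C(F)(F)F
Why: hard O-alkylation under neutral conditions takes place at the more basic lactone carbonyl oxygen to give a 2-methoxy-4-hydroxypyrylium triflate, which loses a proton to the alpha-methoxy-gamma-pyranone; this is the established regiochemical outcome for 3,5-dialkyl-4-hydroxy-2-pyranones with methyl triflate or fluorosulfonate.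

**Step 4**
Reactants: 7 1-bromo-8-chlorooctane; 8 (S)-2-methyloxirane
Product: 11 (S)-11-chloroundecan-2-yl acetate, via 8-chlorooctylmagnesium bromide 9 (not isolated), via bromomagnesium (S)-11-chloroundecan-2-olate 10 (not isolated)
Conditions: Mg, THF, 40 °C; CuI (10 mol %), 8 (1.2 equiv), −30 → 0 °C; Ac2O, 0 °C → rt; dilute aq. HCl
Reagents that add atoms: acetic anhydride, CC(=O)OC(C)=O
Why: Mg inserts into C–Br in preference to C–Cl, the CuI-catalysed Grignard opens the epoxide by SN2 attack at the unsubstituted carbon so the (S)-centre is carried over untouched as the (S)-carbinol, and the magnesium alkoxide is O-acylated in situ.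

**Step 5**
Reactants: 11 (S)-11-chloroundecan-2-yl acetate
Product: 12 (S)-11-iodoundecan-2-yl acetate
Conditions: NaI (3 equiv), butan-2-one, reflux
Reagents that add atoms: sodium iodide, [Na+].[I-]
Why: Finkelstein halide exchange (SN2 at the primary carbon) driven by precipitation of NaCl; the acetate and the remote stereocentre are not affected.

**Step 6**
Reactants: 6 3,5-diethyl-2-methoxy-4H-pyran-4-one; 12 (S)-11-iodoundecan-2-yl acetate
Product: 14 (S)-11-(3,5-diethyl-6-methoxy-4-oxo-4H-pyran-2-yl)undecan-2-yl acetate, via (3,5-diethyl-6-methoxy-4-oxo-4H-pyran-2-yl)zinc chloride 13 (not isolated)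
Conditions: TMPZnCl·LiCl (1.1 equiv to 6; TMP = 2,2,6,6-tetramethylpiperidin-1-yl), THF, 25 °C; then 12 (0.8 equiv), Pd2(dba)3 (2 mol %), tricyclopentylphosphine (8 mol %), N-methylimidazole (1.2 equiv), THF/NMP 2:1, 80 °C
Reagents that add atoms: none
Why: Proposed new method: the only ring C–H of 6 (C6–H, an sp2 C–H alpha to the ring oxygen) is removed by the hindered TMP-zinc amide to give alkenylzinc 13, a metalated enol ether that acts as an acyl-anion-type donor at what is normally the electrophilic beta-carbon of the vinylogous ester; zerovalent palladium carrying the bulky, electron-rich tricyclopentylphosphine adds oxidatively (SN2-type) to the primary C–I bond of 12, N-methylimidazole-activated 13 transmetalates, and reductive elimination outruns beta-hydride elimination, so two normally electrophilic carbons are joined; the closest known reactions are the TMP-zinc metalation and Negishi coupling of chromones and 4-pyranones and the Pd/trialkylphosphine Negishi coupling of alkenyl- and arylzinc halides with unactivated primary alkyl iodides, and the acetate and the remote (S)-centre are spectators.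

## Compound list

1 | heptan-4-one | CCCC(=O)CCC | starting material
2 | methyl 2-ethyl-3-oxohexanoate (racemic, epimerisable at C2) | CCCC(=O)C(CC)C(=O)OC | intermediate
3 | dilithium dienolate of 2 (dilithium 2-ethyl-1-methoxyhexa-1,3-diene-1,3-diolate) | CCC=C([O-])C(CC)=C([O-])OC.[Li+].[Li+] | intermediate
4 | methyl 2-ethyl-4-formyl-3-oxohexanoate (diastereomer and enol mixture) | CCC(C=O)C(=O)C(CC)C(=O)OC | intermediate
5 | 3,5-diethyl-4-hydroxy-2H-pyran-2-one | CCc1coc(=O)c(CC)c1O | intermediate
6 | 3,5-diethyl-2-methoxy-4H-pyran-4-one | CCc1coc(OC)c(CC)c1=O | intermediate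
7 | 1-bromo-8-chlorooctane | ClCCCCCCCCBr | starting material
8 | (S)-2-methyloxirane | C[C@H]1CO1 | starting material
9 | 8-chlorooctylmagnesium bromide | ClCCCCCCCC[Mg]Br | intermediate
10 | bromomagnesium (S)-11-chloroundecan-2-olate | ClCCCCCCCCC[C@H](C)O[Mg]Br | intermediate
11 | (S)-11-chloroundecan-2-yl acetate | ClCCCCCCCCC[C@H](C)OC(C)=O | intermediate
12 | (S)-11-iodoundecan-2-yl acetate | ICCCCCCCCC[C@H](C)OC(C)=O | intermediate
13 | (3,5-diethyl-6-methoxy-4-oxo-4H-pyran-2-yl)zinc chloride | CCc1c([Zn]Cl)oc(OC)c(CC)c1=O | intermediate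
14 | (S)-11-(3,5-diethyl-6-methoxy-4-oxo-4H-pyran-2-yl)undecan-2-yl acetate | CCc1c(CCCCCCCCC[C@H](C)OC(C)=O)oc(OC)c(CC)c1=O | target

## Step count and risks

Total steps: 6. Longest linear sequence: 4 steps (steps 1, 2, 3 and 6); the side branch is steps 4 and 5.

**Step 6 (most likely to fail).** The zinc reagent may transmetalate slowly, and iodide or N-methylimidazole may demethylate the methoxypyranone at 80 °C. The fallback keeps the C6 donor but changes the electrophile to a carbonyl; it sets out from 12 and 6 and comes back at 14. Kornblum oxidation of 12 (DMSO, NaHCO3, 110 °C) gives (S)-11-oxoundecan-2-yl acetate F1. Compound 6 is magnesiated at C6 with TMPMgCl·LiCl (THF, −40 °C) to (3,5-diethyl-6-methoxy-4-oxo-4H-pyran-2-yl)magnesium chloride F2, which adds to the aldehyde at −78 °C to give (2S)-11-(3,5-diethyl-6-methoxy-4-oxo-4H-pyran-2-yl)-11-hydroxyundecan-2-yl acetate F3, an inconsequential mixture of C11 epimers. Acylation with phenyl chlorothionoformate (pyridine, DMAP) gives (2S)-11-(3,5-diethyl-6-methoxy-4-oxo-4H-pyran-2-yl)-11-(phenoxycarbonothioyloxy)undecan-2-yl acetate F4, and Barton–McCombie deoxygenation (Bu3SnH, AIBN, toluene, 80 °C) delivers 14.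

**Step 2.** The formyl Claisen product can transfer a proton to unreacted dianion or be deformylated by methoxide, and the beta-keto aldehyde 4 is fragile. The fallback replaces the Claisen by an aldol and a dehydrogenation; it sets out from 2 (through dianion 3) and comes back at 5. Dianion 3 is treated with monomeric formaldehyde (cracked paraformaldehyde, −78 °C) to give methyl 2-ethyl-4-(hydroxymethyl)-3-oxohexanoate F5. Lactonisation (K2CO3, MeOH, then acid) gives 3,5-diethyl-4-hydroxy-5,6-dihydro-2H-pyran-2-one F6. Dehydrogenation with DDQ (dioxane, 80 °C; hydride loss from C6 next to the ring oxygen, then loss of the C5 proton) gives 5.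

**Step 3.** Methylation could give the isomeric 4-methoxy-2-pyranone, or ring-open the unhindered C6–H product. The fallback avoids the hydroxypyranone; it sets out from 4 (isolated after the acidic quench of step 2, before DBU) and comes back at 6. Appel-type activation of the formyl enol with PPh3/CCl4 (THF, reflux) gives methyl 5-chloro-2,4-diethyl-3-oxopent-4-enoate F7. The ester carbonyl oxygen then closes onto the chlorovinyl carbon and HCl is lost, giving 6 directly with the methoxy group already in place.

## Further compounds

F1 | step 6 | (S)-11-oxoundecan-2-yl acetate | O=CCCCCCCCC[C@H](C)OC(C)=O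
F2 | step 6 | (3,5-diethyl-6-methoxy-4-oxo-4H-pyran-2-yl)magnesium chloride | CCc1c([Mg]Cl)oc(OC)c(CC)c1=O
F3 | step 6 | (2S)-11-(3,5-diethyl-6-methoxy-4-oxo-4H-pyran-2-yl)-11-hydroxyundecan-2-yl acetate | CCc1c(C(O)CCCCCCCC[C@H](C)OC(C)=O)oc(OC)c(CC)c1=O
F4 | step 6 | (2S)-11-(3,5-diethyl-6-methoxy-4-oxo-4H-pyran-2-yl)-11-(phenoxycarbonothioyloxy)undecan-2-yl acetate | CCc1c(C(OC(=S)Oc2ccccc2)CCCCCCCC[C@H](C)OC(C)=O)oc(OC)c(CC)c1=O
F5 | step 2 | methyl 2-ethyl-4-(hydroxymethyl)-3-oxohexanoate | CCC(CO)C(=O)C(CC)C(=O)OC
F6 | step 2 | 3,5-diethyl-4-hydroxy-5,6-dihydro-2H-pyran-2-one | CCC1COC(=O)C(CC)=C1O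
F7 | step 3 | methyl 5-chloro-2,4-diethyl-3-oxopent-4-enoate | ClC=C(CC)C(=O)C(CC)C(=O)OC
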